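**Retrosynthetic overview**

1. Target 27 is read as drawn: (S)-α-aryl-β-hydroxy ketone, (1S,3aR,4S,6aR) furofuran, (2S,3S)-cis-dihydrobenzofuran. It comes from pentabenzyl ether 26 by hydrogenolysis. The cis-dihydrobenzofuran (last ring formed) is closed by SN2 attack of the ring C phenol on a syn benzylic alcohol, and the ring A ketone is restored by re-oxidation.
2. Both Ar–CO–CH(Ar')–CH2O units arise in one twofold enantioselective 1,2-aryl shift (ring B and ring C move from Cβ to Cα) of bis-chalcone 20, induced by a chiral aryl-λ3-iodane and finished by in-flask reduction of the acetal.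
3. Bis-chalcone 20 comes from a double Heck reaction of dibromo furofuran 19 with aryl vinyl ketone 12.
4. Furofuran 19 (first ring system formed, with ring B as OBn and ring C as OTIPS) comes from a proline cross-aldol of 7 with methyl 4-oxobutanoate, a lactone aldol with 8, reduction, and a cationic double cycloetherification.
5. All four arenes come from catechol through guaiacol, vanillin and 5-bromovanillin.

The enantiomer of the lactate-derived iodane that gives the (S) centres in step 14 is fixed in a first screen, and the route is written for it.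

**Route**

Step 1
Reactants: 1 catechol
Product: 2 guaiacol
Conditions: MeI (1.0 equiv), K2CO3 (1.0 equiv), acetone, reflux
Reagents that add atoms: iodomethane, CI
Why: Williamson mono-O-methylation under stoichiometric control; the mono-ether is separated from veratrole and recovered catechol.

Step 2
Reactants: 2 guaiacol; 3 glyoxylic acid
Product: 5 vanillin, via mandelic acid adduct 4 (not isolated)
Conditions: OHCCO2H (50% aq), NaOH, H2O, 30 °C; then CuSO4 (5 mol %), O2, 95 °C; H2SO4
Reagents that add atoms: none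
Why: Para-selective hydroxyalkylation of the phenoxide by glyoxylate followed by copper-catalysed aerobic oxidative decarboxylation of the mandelate (the classical guaiacol–glyoxylic acid vanillin process).

Step 3
Reactants: 5 vanillin
Product: 6 5-bromovanillin
Conditions: Br2, AcOH, rt
Reagents that add atoms: bromine, BrBr
Why: Electrophilic aromatic bromination at the only free position ortho to the phenol.

Step 4
Reactants: 6 5-bromovanillin
Product: 7 4-(benzyloxy)-3-bromo-5-methoxybenzaldehyde
Conditions: BnBr, K2CO3, DMF, 60 °C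
Reagents that add atoms: benzyl bromide, BrCc1ccccc1
Why: Williamson ether synthesis; benzyl will protect the ring B phenol to the end.

Step 5
Reactants: 6 5-bromovanillin
Product: 8 3-bromo-5-methoxy-4-(triisopropylsilyloxy)benzaldehyde
Conditions: TIPSOTf (1.2 equiv), 2,6-lutidine, CH2Cl2, 0 °C → rt
Reagents that add atoms: triisopropylsilyl trifluoromethanesulfonate, CC(C)[Si](OS(=O)(=O)C(F)(F)F)(C(C)C)C(C)C
Why: Silylation of the hindered phenol with a silyl triflate; the silyl ether marks the ring C oxygen for later selective release.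

Step 6
Reactants: 5 vanillin
Product: 9 4-(benzyloxy)-3-methoxybenzaldehyde
Conditions: BnBr, K2CO3, DMF, 60 °C
Reagents that add atoms: benzyl bromide, BrCc1ccccc1
Why: Williamson ether synthesis.

Step 7
Reactants: 9 4-(benzyloxy)-3-methoxybenzaldehyde; 10 vinylmagnesium bromide
Product: 11 racemic 1-[4-(benzyloxy)-3-methoxyphenyl]prop-2-en-1-ol
Conditions: THF, −78 → 0 °C; NH4Cl aq
Reagents that add atoms: none
Why: Grignard 1,2-addition to the aldehyde; the carbinol centre is removed in the next step.

Step 8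
Reactants: 11 racemic allylic alcohol
Product: 12 1-[4-(benzyloxy)-3-methoxyphenyl]prop-2-en-1-one
Conditions: MnO2 (10 equiv), CH2Cl2, rt; used directly
Reagents that add atoms: none
Why: Selective MnO2 oxidation of an allylic, benzylic alcohol to the aryl vinyl ketone.

Step 9
Reactants: 7 4-(benzyloxy)-3-bromo-5-methoxybenzaldehyde; 13 methyl 4-oxobutanoate
Product: 16 hydroxy lactone, via aldol aldehyde 14 (not isolated), via diol ester 15 (not isolated)
Conditions: L-proline (30 mol %), 13 (3 equiv, slow addition), DMF, 4 °C; then MeOH, NaBH4, 0 °C; 1 M HCl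
Reagents that add atoms: none
Why: L-proline enamine cross-aldol (List–Houk transition state, E-enamine on the Re face of the aryl aldehyde) gives the anti aldol and fixes the future bridgehead C6a as (R); immediate borohydride reduction and lactonisation through the primary alcohol prevent retro-aldol and epimerisation.

Step 10
Reactants: 16 hydroxy lactone; 8 3-bromo-5-methoxy-4-(triisopropylsilyloxy)benzaldehyde
Product: 17 bis(hydroxybenzyl) lactone
Conditions: LiN(i-Pr)2 (2.2 equiv), THF, −78 °C; then 8; NH4Cl aq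
Reagents that add atoms: none
Why: Aldol addition of the lactone lithium enolate (alkoxide–enolate dianion); the aldehyde enters trans to the C4 substituent, setting the second bridgehead C3a as (R), and the new carbinol forms mainly anti (cyclic E-enolate, Zimmerman–Traxler), though either epimer serves in step 12.

Step 11
Reactants: 17 bis(hydroxybenzyl) lactone
Product: 18 tetraol
Conditions: LiBH4 (3 equiv), THF, 0 °C → rt
Reagents that add atoms: none
Why: Borohydride reduction of the lactone to the 1,4-diol without touching the aryl bromides, benzyl ether or aryl silyl ether.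

Step 12
Reactants: 18 tetraol
Product: 19 dibromo furofuran
Conditions: TfOH (10 mol %), 4 Å MS, CH2Cl2, −30 → 0 °C; Et3N
Reagents that add atoms: none
Why: Acid-catalysed twofold cycloetherification through benzylic cations (5-exo closure by the primary hydroxyls); each cation is captured on the face that places the aryl group exo, trans to the neighbouring ring bond, so C1 and C4 emerge (S) whatever the carbinol configuration, as in the closure that forms pinoresinol.

Step 13
Reactants: 19 dibromo furofuran; 12 aryl vinyl ketone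
Product: 20 bis-chalcone
Conditions: 12 (2.6 equiv), Pd2(dba)3 (5 mol %), P(t-Bu)3·HBF4 (12 mol %), Cy2NMe (3 equiv), 1,4-dioxane, 80 °C
Reagents that add atoms: none
Why: Twofold Mizoroki–Heck reaction of the two aryl bromides with the enone; syn β-hydride elimination gives both E-enones, and the amine base leaves the aryl silyl ether intact.

Step 14
Reactants: 20 bis-chalcone
Product: 22 bis(benzyloxy ketone), via bis(dibenzyl acetal) 21 (not isolated)
Conditions: C2-symmetric ArI(OAc)2 [Ar = 2,6-bis(1-methoxy-1-oxopropan-2-yloxy)phenyl] (2.6 equiv, whichever enantiomer leads to the (S) α-aryl centres), TMSOTf (5 equiv), BnOH (8 equiv), CH2Cl2, −78 °C; then Et3SiH (8 equiv), −78 → −40 °C; NaHCO3 aq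
Reagents that add atoms: benzyl alcohol, OCc1ccccc1
Why: Proposed new method: twofold enantioselective reductive 1,2-aryl migration, in which the TMSOTf-activated lactate-derived aryl-λ3-iodane adds to Cα of each enone on one face, BnOH adds anti at the benzylic Cβ, and the ortho-oxygenated aryl ring (ring B, ring C) shifts from Cβ to Cα with inversion and loss of the aryl iodide, setting both (S) α-aryl centres and leaving a benzyloxy-oxocarbenium ion that is trapped as dibenzyl acetal 21; Et3SiH with the TMSOTf already present then re-ionises the acetal (activated at −78 °C, unlike the aryl ketone) and hydride reduces the oxocarbenium ion to the benzyl ether faster than α-proton loss, so the configurationally labile β-keto aldehyde is never formed; closest known reaction type is the chiral hypervalent-iodine rearrangement of chalcones to α-aryl β,β-dimethoxy ketones together with silane reduction of acetals, not shown twofold, with benzyl alcohol, or carried through in one flask to the β-alkoxy ketone.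

Step 15
Reactants: 22 bis(benzyloxy ketone)
Product: 23 bis(syn alcohol)
Conditions: Zn(BH4)2 (3 equiv), Et2O/CH2Cl2, −30 → 0 °C; NH4Cl aq
Reagents that add atoms: none
Why: Chelation-controlled hydride reduction (zinc bridges the carbonyl and β-benzyloxy oxygens, hydride enters anti to the α-aryl group, the same sense as Felkin–Anh) gives the 1,2-syn (1R,2S) alcohols on both sides.

Step 16
Reactants: 23 bis(syn alcohol)
Product: 24 ring C phenol
Conditions: Bu4NF (1.2 equiv), AcOH (1.2 equiv), THF, 0 °C
Reagents that add atoms: none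
Why: Buffered fluoride cleavage of the aryl silyl ether, orthogonal to all benzyl ethers, frees only the ring C phenol.

Step 17
Reactants: 24 ring C phenol
Product: 25 cis-dihydrobenzofuran alcohol
Conditions: PPh3 (1.5 equiv), DIAD (1.5 equiv), toluene, −20 → 0 °C
Reagents that add atoms: none
Why: Intramolecular Mitsunobu etherification; SN2 inversion at the (1R) benzylic carbinol by the ring C phenol turns the syn alcohol into the (2S,3S)-cis-dihydrobenzofuran, while the ring A carbinol has no internal nucleophile and stays.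

Step 18
Reactants: 25 cis-dihydrobenzofuran alcohol
Product: 26 pentabenzyl ether of the target
Conditions: Dess–Martin periodinane (1.5 equiv), NaHCO3, CH2Cl2, 0 °C → rt
Reagents that add atoms: none
Why: Dess–Martin oxidation of the remaining benzylic alcohol restores the ring A ketone under buffered, non-basic conditions that leave the adjacent (S) centre untouched.

Step 19
Reactants: 26 pentabenzyl ether of the target
Product: 27 target CNP0174045.1
Conditions: H2 (1 atm), Pd/C (10%), EtOAc/EtOH, rt, monitored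
Reagents that add atoms: none
Why: Catalytic hydrogenolysis removes the three aryl and two primary alkyl benzyl ethers under neutral conditions that preserve the α-aryl ketone centre, the furofuran and the cis-dihydrobenzofuran.

**Compound list**

1 | catechol | Oc1ccccc1O | starting material
2 | guaiacol (2-methoxyphenol) | COc1ccccc1O | intermediate
3 | glyoxylic acid | OC(=O)C=O | starting material
4 | racemic 4-hydroxy-3-methoxymandelic acid | COc1cc(ccc1O)C(O)C(O)=O | intermediate (not isolated)
5 | vanillin | COc1cc(C=O)ccc1O | intermediate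
6 | 5-bromovanillin (3-bromo-4-hydroxy-5-methoxybenzaldehyde) | COc1cc(C=O)cc(Br)c1O | intermediate
7 | 4-(benzyloxy)-3-bromo-5-methoxybenzaldehyde | COc1cc(C=O)cc(Br)c1OCc1ccccc1 | intermediate
8 | 3-bromo-5-methoxy-4-(triisopropylsilyloxy)benzaldehyde | COc1cc(C=O)cc(Br)c1O[Si](C(C)C)(C(C)C)C(C)C | intermediate
9 | 4-(benzyloxy)-3-methoxybenzaldehyde | COc1cc(C=O)ccc1OCc1ccccc1 | intermediate
10 | vinylmagnesium bromide | C=C[Mg]Br | starting material
11 | racemic 1-[4-(benzyloxy)-3-methoxyphenyl]prop-2-en-1-ol | COc1cc(C(O)C=C)ccc1OCc1ccccc1 | intermediate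
12 | 1-[4-(benzyloxy)-3-methoxyphenyl]prop-2-en-1-one | COc1cc(C(=O)C=C)ccc1OCc1ccccc1 | intermediate
13 | methyl 4-oxobutanoate | COC(=O)CCC=O | starting material
14 | methyl (3S,4R)-4-[4-(benzyloxy)-3-bromo-5-methoxyphenyl]-3-formyl-4-hydroxybutanoate | COC(=O)C[C@H](C=O)[C@@H](O)c1cc(Br)c(OCc2ccccc2)c(OC)c1 | intermediate (not isolated)
15 | methyl (3R,4R)-4-[4-(benzyloxy)-3-bromo-5-methoxyphenyl]-4-hydroxy-3-(hydroxymethyl)butanoate | COC(=O)C[C@H](CO)[C@@H](O)c1cc(Br)c(OCc2ccccc2)c(OC)c1 | intermediate (not isolated)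
16 | (4R)-4-{(R)-[4-(benzyloxy)-3-bromo-5-methoxyphenyl](hydroxy)methyl}oxolan-2-one | O=C1C[C@H](CO1)[C@@H](O)c1cc(Br)c(OCc2ccccc2)c(OC)c1 | intermediate
17 | (3S,4R)-4-{(R)-[4-(benzyloxy)-3-bromo-5-methoxyphenyl](hydroxy)methyl}-3-{(R)-[3-bromo-5-methoxy-4-(triisopropylsilyloxy)phenyl](hydroxy)methyl}oxolan-2-one (major carbinol epimer drawn; the minor epimer at the new carbinol is carried along) | O=C1[C@H]([C@@H](O)c2cc(Br)c(O[Si](C(C)C)(C(C)C)C(C)C)c(OC)c2)[C@H](CO1)[C@@H](O)c1cc(Br)c(OCc2ccccc2)c(OC)c1 | intermediate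
18 | (1R,2R,3R,4R)-1-[4-(benzyloxy)-3-bromo-5-methoxyphenyl]-4-[3-bromo-5-methoxy-4-(triisopropylsilyloxy)phenyl]-2,3-bis(hydroxymethyl)butane-1,4-diol (major epimer drawn) | OC[C@H]([C@@H](O)c1cc(Br)c(OCc2ccccc2)c(OC)c1)[C@H](CO)[C@@H](O)c1cc(Br)c(O[Si](C(C)C)(C(C)C)C(C)C)c(OC)c1 | intermediate
19 | (1S,3aR,4S,6aR)-1-[4-(benzyloxy)-3-bromo-5-methoxyphenyl]-4-[3-bromo-5-methoxy-4-(triisopropylsilyloxy)phenyl]tetrahydro-1H,3H-furo[3,4-c]furan | COc1cc(cc(Br)c1OCc1ccccc1)[C@H]1OC[C@H]2[C@@H]1CO[C@@H]2c1cc(Br)c(O[Si](C(C)C)(C(C)C)C(C)C)c(OC)c1 | intermediate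
20 | bis-chalcone: 19 with each Br replaced by (E)-3-[4-(benzyloxy)-3-methoxyphenyl]-3-oxoprop-1-enyl | COc1cc(C(=O)/C=C/c2cc([C@H]3OC[C@H]4[C@@H]3CO[C@@H]4c3cc(OC)c(O[Si](C(C)C)(C(C)C)C(C)C)c(/C=C/C(=O)c4ccc(OCc5ccccc5)c(OC)c4)c3)cc(OC)c2OCc2ccccc2)ccc1OCc1ccccc1 | intermediate
21 | bis(dibenzyl acetal): ring B and ring C each carry (2S)-1,1-bis(benzyloxy)-3-[4-(benzyloxy)-3-methoxyphenyl]-3-oxopropan-2-yl | COc1cc(C(=O)[C@H](C(OCc5ccccc5)OCc5ccccc5)c2cc([C@H]3OC[C@H]4[C@@H]3CO[C@@H]4c3cc(OC)c(O[Si](C(C)C)(C(C)C)C(C)C)c(c3)[C@@H](C(OCc3ccccc3)OCc3ccccc3)C(=O)c3ccc(OCc6ccccc6)c(OC)c3)cc(OC)c2OCc2ccccc2)ccc1OCc1ccccc1 | intermediate (not isolated)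
22 | bis(benzyloxy ketone): ring B and ring C each carry (2S)-1-(benzyloxy)-3-[4-(benzyloxy)-3-methoxyphenyl]-3-oxopropan-2-yl | COc1cc(C(=O)[C@H](COCc5ccccc5)c2cc([C@H]3OC[C@H]4[C@@H]3CO[C@@H]4c3cc(OC)c(O[Si](C(C)C)(C(C)C)C(C)C)c(c3)[C@@H](COCc3ccccc3)C(=O)c3ccc(OCc6ccccc6)c(OC)c3)cc(OC)c2OCc2ccccc2)ccc1OCc1ccccc1 | intermediate
23 | bis(syn alcohol): ring B and ring C each carry (1R,2S)-3-(benzyloxy)-1-[4-(benzyloxy)-3-methoxyphenyl]-1-hydroxypropan-2-yl | COc1cc([C@H](O)[C@H](COCc5ccccc5)c2cc([C@H]3OC[C@H]4[C@@H]3CO[C@@H]4c3cc(OC)c(O[Si](C(C)C)(C(C)C)C(C)C)c(c3)[C@@H](COCc3ccccc3)[C@@H](O)c3ccc(OCc6ccccc6)c(OC)c3)cc(OC)c2OCc2ccccc2)ccc1OCc1ccccc1 | intermediate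
24 | ring C phenol: 23 without the triisopropylsilyl group | COc1cc([C@H](O)[C@H](COCc5ccccc5)c2cc([C@H]3OC[C@H]4[C@@H]3CO[C@@H]4c3cc(OC)c(O)c(c3)[C@@H](COCc3ccccc3)[C@@H](O)c3ccc(OCc6ccccc6)c(OC)c3)cc(OC)c2OCc2ccccc2)ccc1OCc1ccccc1 | intermediate
25 | cis-dihydrobenzofuran alcohol: ring C closed to (2S,3S)-2-[4-(benzyloxy)-3-methoxyphenyl]-3-(benzyloxymethyl)-7-methoxy-2,3-dihydrobenzofuran, ring B side chain still the (1R,2S) alcohol | COc1cc([C@H](O)[C@H](COCc5ccccc5)c2cc([C@H]3OC[C@H]4[C@@H]3CO[C@@H]4c3cc(OC)c4c(c3)[C@@H](COCc3ccccc3)[C@@H](c3ccc(OCc6ccccc6)c(OC)c3)O4)cc(OC)c2OCc2ccccc2)ccc1OCc1ccccc1 | intermediate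
26 | pentabenzyl ether of the target: 25 with the ring B side chain oxidised to the (S)-ketone | COc1cc(C(=O)[C@H](COCc5ccccc5)c2cc([C@H]3OC[C@H]4[C@@H]3CO[C@@H]4c3cc(OC)c4c(c3)[C@@H](COCc3ccccc3)[C@@H](c3ccc(OCc6ccccc6)c(OC)c3)O4)cc(OC)c2OCc2ccccc2)ccc1OCc1ccccc1 | intermediate
27 | CNP0174045.1 | COc1cc(C(=O)[C@H](CO)c2cc([C@H]3OC[C@H]4[C@@H]3CO[C@@H]4c3cc(OC)c4c(c3)[C@@H](CO)[C@@H](c3ccc(O)c(OC)c3)O4)cc(OC)c2O)ccc1O | target

**Totals and risks**

Total step count: 19. Longest linear sequence: 15 steps (steps 1, 2, 3, 4, 9, 10, 11, 12, 13, 14, 15, 16, 17, 18, 19).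

The three steps most likely to fail:

Step 14 (the proposed new step). The risks are incomplete aryl migration of the hindered, only moderately electron-rich rings, loss of enantiopurity through enol ether formation at the oxocarbenium stage, and acid damage to the furofuran. The fallback uses the established form of the rearrangement and separates the redox events. It sets out from 20. The same iodane with TMSOTf and MeOH in CH2Cl2 at −78 °C gives the isolable bis(keto dimethyl acetal) F1. Zn(BH4)2 reduces both ketones to the bis(hydroxy dimethyl acetal) F2. Wet LiBF4 in MeCN unmasks the bis(hydroxy aldehyde) F3, which is reduced at once with NaBH4 to the bis(1,3-diol) F4. Selective benzylation of the two primary hydroxyls through the stannylene acetals (Bu2SnO, then BnBr, Bu4NI, toluene) returns to the route at 23.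

Step 17. The para-benzyloxy group on ring D can open an SN1 path that would leak to the trans isomer. The fallback forms the C2–H bond instead of the C2–O bond. It sets out from 22. Buffered Bu4NF removes the silyl group to give the keto phenol F5, which is in equilibrium with its cyclic hemiketal. Ionic hydrogenation (Et3SiH, BF3·OEt2, CH2Cl2, −78 °C) delivers hydride to the 2-aryl oxocarbenium ion trans to the C3 substituent, so the aryl group ends cis. The ring A ketone has no neighbouring phenol and is left alone. This returns to the route at 26 and skips 23 to 25.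

Step 12. Kinetic exo capture of both benzylic cations may be incomplete, or the product may drift toward the exo/endo equilibrium mixture under acid. The fallback replaces the cationic closure by SN2 closure with inversion, for which the anti,anti configuration of the major epimer is the right one. It sets out from 18, after removal of the minor carbinol epimer. TBSCl and imidazole silylate the two primary hydroxyls to the bis(silyl ether) F6. MsCl and Et3N at −30 °C give the bis(benzylic mesylate) F7. HF·pyridine in THF/pyridine frees the primary hydroxyls, which displace the mesylates with inversion at both benzylic carbons and return to the route at 19.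

**Further compounds**

F1 | step 14 | bis(keto dimethyl acetal): 22 with each CH2OBn replaced by CH(OMe)2 | COc1cc(C(=O)[C@H](C(OC)OC)c2cc([C@H]3OC[C@H]4[C@@H]3CO[C@@H]4c3cc(OC)c(O[Si](C(C)C)(C(C)C)C(C)C)c(c3)[C@@H](C(OC)OC)C(=O)c3ccc(OCc6ccccc6)c(OC)c3)cc(OC)c2OCc2ccccc2)ccc1OCc1ccccc1
F2 | step 14 | bis(hydroxy dimethyl acetal): F1 with both ketones reduced to the syn alcohols | COc1cc([C@H](O)[C@H](C(OC)OC)c2cc([C@H]3OC[C@H]4[C@@H]3CO[C@@H]4c3cc(OC)c(O[Si](C(C)C)(C(C)C)C(C)C)c(c3)[C@@H](C(OC)OC)[C@@H](O)c3ccc(OCc6ccccc6)c(OC)c3)cc(OC)c2OCc2ccccc2)ccc1OCc1ccccc1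
F3 | step 14 | bis(hydroxy aldehyde), not isolated: F2 with both acetals hydrolysed | COc1cc([C@H](O)[C@H](C=O)c2cc([C@H]3OC[C@H]4[C@@H]3CO[C@@H]4c3cc(OC)c(O[Si](C(C)C)(C(C)C)C(C)C)c(c3)[C@@H](C=O)[C@@H](O)c3ccc(OCc6ccccc6)c(OC)c3)cc(OC)c2OCc2ccccc2)ccc1OCc1ccccc1
F4 | step 14 | bis(1,3-diol): 23 with both primary benzyl ethers replaced by free hydroxyls | COc1cc([C@H](O)[C@H](CO)c2cc([C@H]3OC[C@H]4[C@@H]3CO[C@@H]4c3cc(OC)c(O[Si](C(C)C)(C(C)C)C(C)C)c(c3)[C@@H](CO)[C@@H](O)c3ccc(OCc6ccccc6)c(OC)c3)cc(OC)c2OCc2ccccc2)ccc1OCc1ccccc1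
F5 | step 17 | keto phenol: 22 without the triisopropylsilyl group | COc1cc(C(=O)[C@H](COCc5ccccc5)c2cc([C@H]3OC[C@H]4[C@@H]3CO[C@@H]4c3cc(OC)c(O)c(c3)[C@@H](COCc3ccccc3)C(=O)c3ccc(OCc6ccccc6)c(OC)c3)cc(OC)c2OCc2ccccc2)ccc1OCc1ccccc1
F6 | step 12 | bis(primary tert-butyldimethylsilyl ether) of 18 | CC(C)(C)[Si](C)(C)OC[C@H]([C@@H](O)c1cc(Br)c(OCc2ccccc2)c(OC)c1)[C@H](CO[Si](C)(C)C(C)(C)C)[C@@H](O)c1cc(Br)c(O[Si](C(C)C)(C(C)C)C(C)C)c(OC)c1
F7 | step 12 | bis(benzylic mesylate) of F6 | CC(C)(C)[Si](C)(C)OC[C@H]([C@@H](OS(C)(=O)=O)c1cc(Br)c(OCc2ccccc2)c(OC)c1)[C@H](CO[Si](C)(C)C(C)(C)C)[C@@H](OS(C)(=O)=O)c1cc(Br)c(O[Si](C(C)C)(C(C)C)C(C)C)c(OC)c1
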